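## Structural features

The target is a bicyclo[3.3.1]nonan-9-one. Ring A (C1–C6) and ring B (C3, C4, C5, C7, C8, C9) are six-membered, share the C3–C4–C5 unit and have the C4 ketone as the one-carbon bridge. C1 carries the (E)-dodec-2-enamide nitrogen, C3 a bridgehead tertiary hydroxyl, C6 a secondary hydroxyl, C7 a methoxy group, and C8–C9 a cis-epoxide. The seven stereocentres (C1, C6, C5, C7, C8, C9, C3) are contiguous: nitrogen is equatorial on ring A and cis to the axial O6, and the methoxy group and the epoxide oxygen lie on the exo face of ring B, anti to the C2–C1–C6 bridge and syn to the C3 hydroxyl. Fragile groups are the β-hydroxy ketone (C6–OH/C4=O, prone to retro-aldol cleavage of C5–C6 in base), the α-ketol at C3–C4, the epoxide and the conjugated enamide, so the closing steps must be neither basic nor reducing. The real difficulty is the fully substituted carbinol C3, flanked by the ketone, an epoxide carbon and the ring A methylene, together with the need to tell O4 (future ketone) from O6 (future alcohol), which are syn-diaxial on ring A. The key step exploits the C3(OH)–C2H2 unit, which is what an oxirane spiro-fused to ring B at C3 leaves after attack at its methylene carbon, and the nitrogen on C1, which can be carried as a nitro group so that C1 is a nitronate carbon; formation of C1–C2 then closes ring A onto a preformed ring B.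

## Logic of the disconnections

**35 from 34.** Bonds cut: the aminal C–N and C–O6 bonds of the N,O-acetal. The base-labile 35 is released last under mild acid. The demand is that the aryl-stabilised N-acyliminium ion forms faster than the epoxide opens.

**34 from 33 from 32.** Bonds cut: C4=O back to C4–OH, and the two C–O bonds of the C8–C9 epoxide. With N and O6 tied together, O4 is the only secondary alcohol, so no selectivity between O4 and O6 is needed. Epoxidation precedes oxidation so that no ketone meets peracid. The oxygen must come from the exo face, which is both the convex face and the face of the C3 hydroxyl.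

**32 from 27, 30 and 29 (29 from 28).** Bonds cut: the amide C–N bond and both bonds of the aminal carbon. The cis-vicinal N/O6 pair is used to mask O6 with the side chain already on nitrogen. Opening an N-acyl cyclic carbamate with hydroxide is avoided, because hydroxide would normally attack the exocyclic acyl group and the target does not tolerate base. The forward step must trap the ring-closed tautomer by N-acylation.

**27 from 26 from 25.** Bonds cut: none in the skeleton; NH2 goes back to NO2 and the O4/O6 acetal is restored. The acetal is removed before the reduction so that no aldehyde is present beside the amine under reducing conditions.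

**25 from 23 (key step).** Bond cut: C1–C2, which opens ring A. This gives a monocyclic ring B carrying a spiro-oxirane at C3 and a nitromethyl arm at C6. C2 must be syn to O4 and to the C5 arm, the oxirane oxygen anti, and O4 and O6 must be protected.

**23 from 22.** Bond cut: acetal carbon–O6. The tether is made by oxidation of the O4 benzylic ether, so O4 is never free next to the oxirane (no Payne rearrangement) and no Brønsted acid meets the allylic oxirane. A monoaryl acetal is preferred to a gem-dimethyl acetal because the dioxane must leave its chair during ring closure. A gem-dimethyl acetal would then push a methyl group against H5 or C2, whereas here only hydrogen takes the crowded position.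

**22 from 20 and 21.** Bond cut: C1–C6 (nitroaldol). Both β-oxygen substituents of 20 are expected to favour the wrong C6 epimer, so the catalyst has to control the face.

**20 from 18.** Bond cut: C6=CH2. A vinyl group is an aldehyde equivalent that survives every earlier step. The forward step must cleave it in the presence of the ring alkene.

**18 from 16 from 14 and 15.** Bonds cut: C3–O and C2–O of the oxirane, then C3=C2. Direct methylene transfer to the ketone of 14 would deliver carbon anti to the axial C4–O bond and syn to the axial H5, giving the C3 epimer. Carbon is therefore put on first without a stereocentre, and oxygen is then added to C3 from the open face.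

**14 from 12 from 11.** Bonds cut: C8=C9 back to the aldol, then C8–C9 (Ferrier carbocyclisation). All six ring B carbons come from one hexose: sugar C1–C6 become C8, C7, C5, C4, C3 and C9.

**11 from 10 from 9 from 8.** Bonds cut: sugar C5=C6, C6–I, and the O6–acetal carbon bond. Reductive opening of the arylidene acetal leaves the benzylic ether on O4, where it is needed in 23.

**8 from 7 from 5 and 6.** Bonds cut: O–CH3 and sugar C3–vinyl. The arm on C5 must be anti to the C7 methoxy group and syn to O4 (altro), which is inverted relative to O3 of a gluco- or manno-pyranoside. Trans-diaxial opening of 5 gives exactly this and frees only the oxygen that is to be methylated.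

**5 from 3 from 1 and 2.** Bonds cut: the oxirane C2–O bond and the two acetal C–O bonds. The gluco diol supplies the manno oxirane by inversion at sugar C2; sugar C4 is kept.

## Other disconnections considered

Alternative 1: The cut is C1–N. The C6 carbamate A2 of the nitrogen-free epoxy ketol would be oxidised with PhI(OAc)2 and MgO under Rh2(OAc)4 catalysis to a rhodium nitrene that inserts into the cis C1–H bond, giving the cis-fused oxazolidinone A1.
- In favour: insertion proceeds with retention and the five-membered tether can only reach the equatorial C1–H, so the C1 configuration is fixed by geometry. On this point it is the equal of, or better than, equilibration through a nitronate. It also avoids the nitro reduction and forms the N/O6 bridge in the same step, which is better in step count at that stage.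
- Against: C1–H is an unactivated secondary C–H in an electron-poor, heavily oxygenated cage, and the tertiary C5–H is also β to the carbamate. Without the nitro group, ring A needs a different C–C bond-forming closure. A1 must still be N-acylated and opened at the ring carbonyl, a step in which hydroxide normally attacks the exocyclic acyl group and which exposes the β-hydroxy ketone to base.
- Comparison: the chosen plan uses nitrogen to build the skeleton; Alternative 1 adds it late by a reaction of uncertain site selectivity. The overall step count would be similar.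

Alternative 2: The cuts are C4–C5 and O–C6. NaOCl would oxidise the aldoxime of the (Z,Z)-cyclooctadiene A4 to a nitrile oxide that adds across the ring to C5=C6, closing ring A, ring B and an isoxazoline in A3.
- In favour: two rings and two stereocentres (C5, C6) form in one stereospecific syn addition. The isoxazoline is a masked β-hydroxy ketone with exactly the C4=O/C6–OH pattern, so neither the O4/O6 distinction nor a C4 oxidation is needed. This is better than the chosen plan in redox economy, and nitrogen is already a carbamate.
- Against: A4 is an eight-membered diene with three stereocentres including the quaternary C3. Medium-ring assembly and the facial course of a transannular addition are much less predictable than a chair-like 6-exo-tet closure. N–O cleavage must also spare the C8=C9 alkene.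
- Comparison: structurally more convergent at the key step, mechanistically concerted rather than SN2, but the route to A4 is likely to cost more steps than the sugar-based route to 23.

Alternative 3: The cut is C7–OMe together with a one-carbon ring expansion. AgClO4 in methanol would ionise the exo gem-dibromocyclopropane A6, the C7–C9 bond would open to an allyl cation, and methanol would add at C7 to give the vinyl bromide A5.
- In favour: ring A and the N/O6 pair are in place before ring B is expanded. Methanol is expected on the exo face, so C7 would be set as reliably as by taking it from the sugar (equal on that point). The vinyl bromide is a usable handle.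
- Against: methanol may add at C9 instead of C7. The α-silyloxy ketone must survive carbene addition and silver ion. The bromine must be removed before or after epoxidation, which costs steps. A6 with its four stereocentres is no simpler to make than 23.
- Comparison: a cationic ring expansion with a regiochemical question against an SN2 closure without one; step count similar or longer.

Key step: step 15

Remark: atom labels C1–C9 are those of the target in all carbocycles; "sugar C" labels refer to the pyranoside.
Remark: 12, 23, 25 and 32–34 are drawn as the epimer expected on steric grounds at C8, the acetal carbon and the aminal carbon; 19 is drawn without configuration at C6. All these centres are removed later, so any epimer converges.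

Step 1
Reactants: 1 methyl α-D-glucopyranoside; 2 4-methoxybenzaldehyde dimethyl acetal
Product: 3 methyl 4,6-O-(4-methoxybenzylidene)-α-D-glucopyranoside
Conditions: 2, CSA (cat.), DMF, 60 °C, reduced pressure
Reagents that add atoms: 4-methoxybenzaldehyde dimethyl acetal, COc1ccc(C(OC)OC)cc1
Why: Acid-catalysed acetal exchange under thermodynamic control gives the six-membered 4,6-acetal with the aryl group equatorial (R acetal carbon).

Step 2
Reactants: 3 methyl 4,6-O-(4-methoxybenzylidene)-α-D-glucopyranoside
Product: 5 methyl 2,3-anhydro-4,6-O-(4-methoxybenzylidene)-α-D-mannopyranoside, via 2-O-tosylate 4 (not isolated)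
Conditions: NaH (2.5 equiv), N-tosylimidazole (1.1 equiv), DMF, 0 °C → rt
Reagents that add atoms: none
Why: The more acidic 2-OH is sulfonylated first and the trans C3 alkoxide displaces the tosylate (intramolecular Williamson reaction) with inversion at sugar C2; this puts the oxygen that becomes the C7 methoxy oxygen on the β face.

Step 3
Reactants: 5 methyl 2,3-anhydro-4,6-O-(4-methoxybenzylidene)-α-D-mannopyranoside; 6 vinylmagnesium bromide
Product: 7 methyl 3-deoxy-4,6-O-(4-methoxybenzylidene)-3-C-vinyl-α-D-altropyranoside
Conditions: CH2=CHMgBr (3 equiv), CuI (10 mol%), THF, −30 → 0 °C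
Reagents that add atoms: vinylmagnesium bromide, C=C[Mg]Br
Why: Copper-catalysed Grignard opening of the epoxide; in the acetal-locked chair the Fürst–Plattner rule requires trans-diaxial attack at sugar C3 from the α face, which sets C5 with the arm anti to O2 and syn to O4.

Step 4
Reactants: 7 methyl 3-deoxy-4,6-O-(4-methoxybenzylidene)-3-C-vinyl-α-D-altropyranoside
Product: 8 methyl 3-deoxy-4,6-O-(4-methoxybenzylidene)-2-O-methyl-3-C-vinyl-α-D-altropyranoside
Conditions: NaH, MeI, DMF, 0 °C → rt
Reagents that add atoms: iodomethane, CI
Why: Williamson ether synthesis on the only free hydroxyl; it installs the C7 methoxy group.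

Step 5
Reactants: 8 methyl 3-deoxy-4,6-O-(4-methoxybenzylidene)-2-O-methyl-3-C-vinyl-α-D-altropyranoside
Product: 9 methyl 3-deoxy-4-O-(4-methoxybenzyl)-2-O-methyl-3-C-vinyl-α-D-altropyranoside
Conditions: i-Bu2AlH (3 equiv), CH2Cl2, −20 → 0 °C; H2O work-up
Reagents that add atoms: none
Why: Regioselective reductive opening of the arylidene acetal: aluminium binds the less hindered primary O6 and hydride goes to the acetal carbon, so the benzylic ether stays on O4; the vinyl group is inert at this temperature.

Step 6
Reactants: 9 methyl 3-deoxy-4-O-(4-methoxybenzyl)-2-O-methyl-3-C-vinyl-α-D-altropyranoside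
Product: 10 methyl 3,6-dideoxy-6-iodo-4-O-(4-methoxybenzyl)-2-O-methyl-3-C-vinyl-α-D-altropyranoside
Conditions: I2, PPh3, imidazole, toluene, 60 °C
Reagents that add atoms: iodine, II
Why: Appel-type iodination of the primary alcohol by SN2 displacement of the alkoxyphosphonium ion.

Step 7
Reactants: 10 methyl 3,6-dideoxy-6-iodo-4-O-(4-methoxybenzyl)-2-O-methyl-3-C-vinyl-α-D-altropyranoside
Product: 11 methyl 3,6-dideoxy-4-O-(4-methoxybenzyl)-2-O-methyl-3-C-vinyl-α-D-arabino-hex-5-enopyranoside
Conditions: KOt-Bu, THF, 0 °C → rt
Reagents that add atoms: none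
Why: E2 dehydroiodination gives the exocyclic enol ether needed for the carbocyclisation.

Step 8
Reactants: 11 methyl 3,6-dideoxy-4-O-(4-methoxybenzyl)-2-O-methyl-3-C-vinyl-α-D-arabino-hex-5-enopyranoside
Product: 12 5-hydroxy-4-methoxy-2-(4-methoxybenzyloxy)-3-vinylcyclohexan-1-one (C3 ketone; O4 and vinyl cis; methoxy trans to vinyl)
Conditions: Hg(OCOCF3)2 (10 mol%), acetone–H2O 4:1, rt
Reagents that add atoms: water, O
Why: Ferrier carbocyclisation: divalent mercury hydroxymercurates the enol ether, the hemiketal collapses with loss of methanol to a keto aldehyde, and intramolecular aldol closure of C9 onto C8 forms ring B; the C8 carbinol is expected mainly trans to the C5 vinyl group and is erased in step 9.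

Step 9
Reactants: 12 5-hydroxy-4-methoxy-2-(4-methoxybenzyloxy)-3-vinylcyclohexan-1-one
Product: 14 4-methoxy-6-(4-methoxybenzyloxy)-5-vinylcyclohex-2-en-1-one, via C8 mesylate 13 (not isolated)
Conditions: MsCl, Et3N, CH2Cl2, 0 °C → rt
Reagents that add atoms: none
Why: Mesylation followed by E1cB elimination gives the enone with C8=C9; the mild amine base should leave the α′ centre C4 untouched, as is usual for Ferrier-derived enones.

Step 10
Reactants: 14 4-methoxy-6-(4-methoxybenzyloxy)-5-vinylcyclohex-2-en-1-one; 15 methyltriphenylphosphonium bromide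
Product: 16 6-methoxy-4-(4-methoxybenzyloxy)-3-methylidene-5-vinylcyclohex-1-ene
Conditions: 15, KN(SiMe3)2, THF, −78 → 0 °C
Reagents that add atoms: methyltriphenylphosphonium bromide, C[P+](c1ccccc1)(c1ccccc1)c1ccccc1.[Br-]
Why: Wittig methylenation of the enone carbonyl puts C2 on C3 without creating a stereocentre; the salt-free ylide at low temperature limits enolisation at C4.

Step 11
Reactants: 16 6-methoxy-4-(4-methoxybenzyloxy)-3-methylidene-5-vinylcyclohex-1-ene
Product: 18 6-methoxy-8-(4-methoxybenzyloxy)-7-vinyl-1-oxaspiro[2.5]oct-4-ene (C2 syn to O4 and to the vinyl group), via bromohydrin 17 (not isolated)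
Conditions: NBS (1.05 equiv), THF–H2O 4:1, 0 °C; then K2CO3, MeOH, 0 °C → rt
Reagents that add atoms: water, O
Why: Halohydrin formation then Williamson closure: bromine adds to the terminal carbon of the diene (as in the bromohydrin of isoprene) and water takes the tertiary allylic C3 from the face opposite O4 and the C5 arm, which sets C3 with the oxirane oxygen anti and C2 syn to both. The PMB ether keeps O4 out of any Payne rearrangement.

Step 12
Reactants: 18 6-methoxy-8-(4-methoxybenzyloxy)-7-vinyl-1-oxaspiro[2.5]oct-4-ene
Product: 20 6-methoxy-8-(4-methoxybenzyloxy)-1-oxaspiro[2.5]oct-4-ene-7-carbaldehyde, via vicinal diol 19 (not isolated)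
Conditions: OsO4 (2 mol%), NaIO4 (3 equiv), 2,6-lutidine, dioxane–H2O 3:1, 0 °C → rt
Reagents that add atoms: osmium tetroxide, O=[Os](=O)(=O)=O; sodium periodate (terminal oxidant), [Na+].[O-]I(=O)(=O)=O
Why: Lemieux–Johnson cleavage; osmylation should prefer the monosubstituted vinyl group to the ring alkene, which is cis-disubstituted, next to a quaternary carbon and deactivated by two allylic C–O bonds.

Step 13
Reactants: 20 6-methoxy-8-(4-methoxybenzyloxy)-1-oxaspiro[2.5]oct-4-ene-7-carbaldehyde; 21 nitromethane
Product: 22 (1R)-1-[6-methoxy-8-(4-methoxybenzyloxy)-1-oxaspiro[2.5]oct-4-en-7-yl]-2-nitroethanol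
Conditions: 21 (10 equiv), Cu(OAc)2·H2O (10 mol%), indane-derived bis(oxazoline) ligand (11 mol%; the enantiomer that sends nitronate to the Si face), EtOH, 0 °C
Reagents that add atoms: nitromethane, C[N+](=O)[O-]
Why: Copper-catalysed asymmetric Henry reaction; the chiral complex selects the Si face of the aldehyde and sets C6 as R, and the weakly basic acetate avoids epimerisation at C5 and β-elimination.

Step 14
Reactants: 22 (1R)-1-[6-methoxy-8-(4-methoxybenzyloxy)-1-oxaspiro[2.5]oct-4-en-7-yl]-2-nitroethanol
Product: 23 O4,O6-(4-methoxybenzylidene) acetal of 22: ring B cyclohexene with the C3 spiro-oxirane and a cis-fused 2-aryl-1,3-dioxane bearing the nitromethyl group on C6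
Conditions: DDQ (1.2 equiv), 4 Å MS, CH2Cl2, 0 °C
Reagents that add atoms: none
Why: Oxidative acetalisation: DDQ turns the 4-methoxybenzyl ether into an oxocarbenium ion that the 1,3-related C6 hydroxyl traps, with the aryl group equatorial on the new dioxane.

Step 15
Reactants: 23 O4,O6-(4-methoxybenzylidene) acetal of 22
Product: 25 tricyclic nitro alcohol (C1 nitro equatorial, C3 hydroxyl, O4,O6-(4-methoxybenzylidene) acetal, C8=C9), via C1 epimer 24 (not isolated)
Conditions: DBU (1.5 equiv), MeCN, 0 → 40 °C
Reagents that add atoms: none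
Why: DBU deprotonates C1 and the nitronate carbon attacks the methylene carbon C2 of the spiro-oxirane in an SN2 reaction, the known intramolecular C-alkylation of a nitronate by an epoxide. Ring A closes in the 6-exo-tet mode, and with the oxirane oxygen equatorial on the forming chair the C1···C2–O angle is close to 180°. The oxirane oxygen becomes the C3 hydroxyl with the configuration set in step 11. The only new stereocentre is C1: both epimers interconvert through the nitronate and the product should settle with the nitro group equatorial on the convex face, because the axial epimer 24 points into ring B. The step needs C- over O-alkylation, secured because O-attack would require an eight-membered ring. It needs SN2 at C2 over SN2′ at C8, secured by the cis-fused dioxane, which holds C1 next to C2 on the C4 side of C5. It also needs no loss of O6 from the nitronate, since an acetal oxygen is a poor leaving group and can add back. The dioxane has to twist out of its chair, and its monoaryl acetal carbon then puts only hydrogen in the crowded position.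

Step 16
Reactants: 25 tricyclic nitro alcohol
Product: 26 6-methoxy-3-nitrobicyclo[3.3.1]non-7-ene-1,4,9-triol (target labels: C1 nitro; C3, C4 and C6 hydroxyls; C7 methoxy)
Conditions: AcOH–H2O 4:1, 40 °C
Reagents that add atoms: none
Why: Acid hydrolysis of the strained arylidene acetal; the bridgehead allylic C3 carbinol cannot ionise and the nitro group is inert to acid.

Step 17
Reactants: 26 6-methoxy-3-nitrobicyclo[3.3.1]non-7-ene-1,4,9-triol
Product: 27 3-amino-6-methoxybicyclo[3.3.1]non-7-ene-1,4,9-triol
Conditions: Zn dust, AcOH–THF 1:1, rt → 40 °C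
Reagents that add atoms: none
Why: Dissolving-metal reduction of the aliphatic nitro group to the primary amine with retention at C1; no base is present, so the β-nitro alcohol cannot undergo a retro-Henry reaction.

Step 18
Reactants: 28 (E)-dodec-2-enoic acid
Product: 29 (E)-dodec-2-enoyl chloride
Conditions: (COCl)2, DMF (cat.), CH2Cl2, 0 °C → rt
Reagents that add atoms: oxalyl chloride, O=C(Cl)C(=O)Cl
Why: Acid chloride formation through the chloroiminium ion from DMF; the E alkene is untouched.

Step 19
Reactants: 27 3-amino-6-methoxybicyclo[3.3.1]non-7-ene-1,4,9-triol; 30 4-methoxybenzaldehyde; 29 (E)-dodec-2-enoyl chloride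
Product: 32 N-[(E)-dodec-2-enoyl]-2-(4-methoxyphenyl)oxazolidine fused cis across C1–N and C6–O, with free C3 and C4 hydroxyls, via Schiff base 31 (not isolated)
Conditions: 30, 4 Å MS, CH2Cl2, rt; then 29, pyridine, −20 → 0 °C
Reagents that add atoms: 4-methoxybenzaldehyde, COc1ccc(C=O)cc1; (E)-dodec-2-enoyl chloride, CCCCCCCCC/C=C/C(=O)Cl
Why: Imine formation then N-acylation: the N-acyliminium ion is captured by the cis-vicinal O6 hydroxyl (ring–chain tautomer trapped as the N-acyl oxazolidine), which forms the amide bond and masks O6 in one operation. Pyridine at low temperature limits deconjugation of the acid chloride.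

Step 20
Reactants: 32 N-acyl oxazolidine diol
Product: 33 C8–C9 exo-epoxide of 32
Conditions: mCPBA, CH2Cl2, 0 °C → rt
Reagents that add atoms: 3-chloroperbenzoic acid, OOC(=O)c1cccc(Cl)c1
Why: Prilezhaev epoxidation from the convex exo face of ring B, syn to and hydrogen-bond directed by the allylic C3 hydroxyl, sets C8 and C9. The concave face is blocked by ring A, the electron-poor enamide alkene does not react, and no ketone is yet present for a Baeyer–Villiger reaction.

Step 21
Reactants: 33 C8–C9 exo-epoxide of 32
Product: 34 C4 ketone of 33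
Conditions: IBX, DMSO, rt
Reagents that add atoms: none
Why: IBX oxidises the only secondary alcohol and converts 1,2-diols to α-ketols without C–C cleavage; C5 is a bridgehead and cannot epimerise.

Step 22
Reactants: 34 C4 ketone of 33
Product: 35 CNP0137540.1
Conditions: TFA–H2O–CH2Cl2 1:1:18, 0 °C
Reagents that add atoms: none
Why: Acid hydrolysis of the N-acyl N,O-acetal through the aryl-stabilised N-acyliminium ion frees N–H and O6–H without base, so the β-hydroxy ketone, α-ketol and epoxide are not exposed to retro-aldol or rearrangement conditions.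

## Compound list

1 | methyl α-D-glucopyranoside | CO[C@H]1O[C@H](CO)[C@@H](O)[C@H](O)[C@H]1O | starting material
2 | 4-methoxybenzaldehyde dimethyl acetal | COc1ccc(C(OC)OC)cc1 | starting material
3 | methyl 4,6-O-(4-methoxybenzylidene)-α-D-glucopyranoside | CO[C@H]1O[C@@H]2CO[C@@H](c3ccc(OC)cc3)O[C@H]2[C@H](O)[C@H]1O | intermediate
4 | methyl 4,6-O-(4-methoxybenzylidene)-2-O-tosyl-α-D-glucopyranoside | CO[C@H]1O[C@@H]2CO[C@@H](c3ccc(OC)cc3)O[C@H]2[C@H](O)[C@H]1OS(=O)(=O)c4ccc(C)cc4 | intermediate
5 | methyl 2,3-anhydro-4,6-O-(4-methoxybenzylidene)-α-D-mannopyranoside | CO[C@H]1O[C@@H]2CO[C@@H](c3ccc(OC)cc3)O[C@H]2[C@@H]4O[C@H]14 | intermediate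
6 | vinylmagnesium bromide | C=C[Mg]Br | starting material
7 | methyl 3-deoxy-4,6-O-(4-methoxybenzylidene)-3-C-vinyl-α-D-altropyranoside | CO[C@H]1O[C@@H]2CO[C@@H](c3ccc(OC)cc3)O[C@H]2[C@@H](C=C)[C@@H]1O | intermediate
8 | methyl 3-deoxy-4,6-O-(4-methoxybenzylidene)-2-O-methyl-3-C-vinyl-α-D-altropyranoside | CO[C@H]1O[C@@H]2CO[C@@H](c3ccc(OC)cc3)O[C@H]2[C@@H](C=C)[C@@H]1OC | intermediate
9 | methyl 3-deoxy-4-O-(4-methoxybenzyl)-2-O-methyl-3-C-vinyl-α-D-altropyranoside | CO[C@H]1O[C@H](CO)[C@@H](OCc2ccc(OC)cc2)[C@@H](C=C)[C@@H]1OC | intermediate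
10 | methyl 3,6-dideoxy-6-iodo-4-O-(4-methoxybenzyl)-2-O-methyl-3-C-vinyl-α-D-altropyranoside | CO[C@H]1O[C@H](CI)[C@@H](OCc2ccc(OC)cc2)[C@@H](C=C)[C@@H]1OC | intermediate
11 | methyl 3,6-dideoxy-4-O-(4-methoxybenzyl)-2-O-methyl-3-C-vinyl-α-D-arabino-hex-5-enopyranoside | CO[C@H]1OC(=C)[C@@H](OCc2ccc(OC)cc2)[C@@H](C=C)[C@@H]1OC | intermediate
12 | 5-hydroxy-4-methoxy-2-(4-methoxybenzyloxy)-3-vinylcyclohexan-1-one (2,3-cis, 3,4-trans, 4,5-cis) | O=C1C[C@@H](O)[C@@H](OC)[C@H](C=C)[C@@H]1OCc2ccc(OC)cc2 | intermediate
13 | C8 mesylate of 12 | O=C1C[C@@H](OS(C)(=O)=O)[C@@H](OC)[C@H](C=C)[C@@H]1OCc2ccc(OC)cc2 | intermediate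
14 | 4-methoxy-6-(4-methoxybenzyloxy)-5-vinylcyclohex-2-en-1-one (5,6-cis, 4,5-trans) | O=C1C=C[C@@H](OC)[C@H](C=C)[C@@H]1OCc2ccc(OC)cc2 | intermediate
15 | methyltriphenylphosphonium bromide | C[P+](c1ccccc1)(c1ccccc1)c1ccccc1.[Br-] | starting material
16 | 6-methoxy-4-(4-methoxybenzyloxy)-3-methylidene-5-vinylcyclohex-1-ene | C=C1C=C[C@@H](OC)[C@H](C=C)[C@@H]1OCc2ccc(OC)cc2 | intermediate
17 | 1-(bromomethyl)-4-methoxy-6-(4-methoxybenzyloxy)-5-vinylcyclohex-2-en-1-ol (OH anti to O6-benzyl ether and vinyl) | BrC[C@]1(O)C=C[C@@H](OC)[C@H](C=C)[C@@H]1OCc2ccc(OC)cc2 | intermediate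
18 | 6-methoxy-8-(4-methoxybenzyloxy)-7-vinyl-1-oxaspiro[2.5]oct-4-ene | C1O[C@]12C=C[C@@H](OC)[C@H](C=C)[C@@H]2OCc3ccc(OC)cc3 | intermediate
19 | 1-[6-methoxy-8-(4-methoxybenzyloxy)-1-oxaspiro[2.5]oct-4-en-7-yl]ethane-1,2-diol (carbinol epimers) | C1O[C@]12C=C[C@@H](OC)[C@H](C(O)CO)[C@@H]2OCc3ccc(OC)cc3 | intermediate
20 | 6-methoxy-8-(4-methoxybenzyloxy)-1-oxaspiro[2.5]oct-4-ene-7-carbaldehyde | C1O[C@]12C=C[C@@H](OC)[C@H](C=O)[C@@H]2OCc3ccc(OC)cc3 | intermediate
21 | nitromethane | C[N+](=O)[O-] | starting material
22 | (1R)-1-[6-methoxy-8-(4-methoxybenzyloxy)-1-oxaspiro[2.5]oct-4-en-7-yl]-2-nitroethanol | C1O[C@]12C=C[C@@H](OC)[C@H]([C@@H](O)C[N+](=O)[O-])[C@@H]2OCc3ccc(OC)cc3 | intermediate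
23 | key-step precursor: ring B spiro-oxirane with nitromethyl arm, O4 and O6 as 4-methoxybenzylidene acetal | O=[N+]([O-])C[C@@H]1O[C@H](c4ccc(OC)cc4)O[C@H]2[C@@H]1[C@H](OC)C=C[C@@]23CO3 | intermediate
24 | C1 epimer of 25 (axial nitro) | O=[N+]([O-])[C@@H]1C[C@@]2(O)[C@H]3O[C@@H](c4ccc(OC)cc4)O[C@@H]1[C@H]3[C@H](OC)C=C2 | intermediate
25 | key-step product: tricyclic nitro alcohol, O4 and O6 as 4-methoxybenzylidene acetal | O=[N+]([O-])[C@H]1C[C@@]2(O)[C@H]3O[C@@H](c4ccc(OC)cc4)O[C@@H]1[C@H]3[C@H](OC)C=C2 | intermediate
26 | 6-methoxy-3-nitrobicyclo[3.3.1]non-7-ene-1,4,9-triol | O=[N+]([O-])[C@H]1C[C@@]2(O)[C@@H](O)[C@@H]([C@H]1O)[C@H](OC)C=C2 | intermediate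
27 | 3-amino-6-methoxybicyclo[3.3.1]non-7-ene-1,4,9-triol | N[C@H]1C[C@@]2(O)[C@@H](O)[C@@H]([C@H]1O)[C@H](OC)C=C2 | intermediate
28 | (E)-dodec-2-enoic acid | CCCCCCCCC/C=C/C(=O)O | starting material
29 | (E)-dodec-2-enoyl chloride | CCCCCCCCC/C=C/C(=O)Cl | intermediate
30 | 4-methoxybenzaldehyde | COc1ccc(C=O)cc1 | starting material
31 | N-(4-methoxybenzylidene) derivative of 27 (Schiff base, in equilibrium with the oxazolidine) | COc1ccc(cc1)/C=N/[C@H]1C[C@@]2(O)[C@@H](O)[C@@H]([C@H]1O)[C@H](OC)C=C2 | intermediate
32 | N-[(E)-dodec-2-enoyl]-2-(4-methoxyphenyl)oxazolidine across C1–N/C6–O, C3 and C4 hydroxyls free | CCCCCCCCC/C=C/C(=O)N1[C@@H](c4ccc(OC)cc4)O[C@H]2[C@@H]1C[C@@]3(O)[C@@H](O)[C@@H]2[C@H](OC)C=C3 | intermediate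
33 | C8–C9 exo-epoxide of 32 | CCCCCCCCC/C=C/C(=O)N1[C@@H](c4ccc(OC)cc4)O[C@H]2[C@@H]1C[C@@]3(O)[C@@H](O)[C@@H]2[C@H](OC)[C@@H]5O[C@@H]53 | intermediate
34 | C4 ketone of 33 | CCCCCCCCC/C=C/C(=O)N1[C@@H](c4ccc(OC)cc4)O[C@H]2[C@@H]1C[C@@]3(O)C(=O)[C@@H]2[C@H](OC)[C@@H]5O[C@@H]53 | intermediate
35 | CNP0137540.1 | CCCCCCCCC/C=C/C(=O)N[C@H]1C[C@@]2(O)C(=O)[C@@H]([C@H]1O)[C@H](OC)[C@@H]1O[C@@H]12 | target

Total step count: 22. Longest linear sequence: 21 steps (steps 1–17 and 19–22; step 18 is the side-chain branch).

## Least certain steps

**Step 15 (key step).** The most likely failure is slow ring closure, because the cis-fused dioxane must leave its chair to bring C1 over C2. That would give time for loss of O6 from the nitronate (opening of the acetal to a nitroalkene) or for allylic attack at C8.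
Fallback: set out from 22 and drop the tether. Silylation of O6 (Et3SiOTf, 2,6-lutidine) gives the triethylsilyl ether F1. DBU closes ring A on the untethered chain to the bicyclic nitro alcohol F2 with separate O4 and O6 ethers. DDQ in wet CH2Cl2 removes the benzylic ether to give the C4 alcohol F3, and aqueous AcOH removes the silyl group, returning to the route at 26.

**Step 11.** The allylic cation may be captured by water at C8 (1,4-addition), or bromine may attack the vinyl group or the anisyl ring.
Fallback: set out from 16 and transfer oxygen directly to the exocyclic alkene with dimethyldioxirane in acetone at −20 °C. This is a concerted epoxidation from the same open face with no cationic intermediate, and it returns at 18 with no new compound.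

**Step 12.** Osmylation may not discriminate well enough between the vinyl group and the ring alkene, and the α-branched aldehyde may epimerise.
Fallback: set out from 14, where the ring alkene is an electron-poor enone, and carry C6 as a protected alcohol.
- Ozonolysis (O3, CH2Cl2–MeOH, −78 °C; Me2S) should cleave only the vinyl group to the keto aldehyde F4.
- NaBH(OAc)3 reduces the aldehyde to the hydroxy enone F5, and t-BuMe2SiCl/imidazole gives the silyl ether F6.
- Wittig methylenation as in step 10 gives the diene F7; NBS/H2O gives the bromohydrin F8 and K2CO3 the spiro-oxirane F9.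
- Bu4NF frees the primary alcohol F10, and Dess–Martin periodinane returns to the route at 20.

**Step 13.** Double diastereoselection may be mismatched, since both β-oxygen substituents are expected to favour the 6S epimer; this would erode facial selectivity at C6.
Fallback: set out from 20 and set C6 by hydride delivery instead. An unselective Henry reaction (Et3N cat.) gives 22 with its C6 epimer F11. Dess–Martin periodinane oxidises the mixture to the α-nitro ketone F12. Asymmetric transfer hydrogenation with RuCl(p-cymene)(TsDPEN) (ligand enantiomer chosen for the R carbinol) in HCO2H–Et3N returns to the route at 22.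

**Step 19.** O-acylation of the C4 hydroxyl, deconjugation of the acid chloride through a vinylketene, or incomplete ring closure of the N-acyliminium ion may compete.
Fallback: set out from 27. Acylate nitrogen alone with 29 under two-phase NaHCO3 conditions to the amide triol F13. Silylate the less hindered C6 hydroxyl (t-BuMe2SiCl, imidazole; O4 is flanked by the quaternary C3) to F14. Epoxidise with mCPBA to F15 and oxidise with IBX to the ketone F16. Remove the silyl group with Bu4NF buffered with AcOH, returning at 35.

## Further compounds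

F1 | step 15 | O6-triethylsilyl ether of 22 | C1O[C@]12C=C[C@@H](OC)[C@H]([C@@H](O[Si](CC)(CC)CC)C[N+](=O)[O-])[C@@H]2OCc3ccc(OC)cc3
F2 | step 15 | bicyclic nitro alcohol with O4 4-methoxybenzyl ether and O6 triethylsilyl ether | O=[N+]([O-])[C@H]1C[C@@]2(O)[C@@H](OCc3ccc(OC)cc3)[C@@H]([C@H]1O[Si](CC)(CC)CC)[C@H](OC)C=C2
F3 | step 15 | O6-triethylsilyl ether of 26 | O=[N+]([O-])[C@H]1C[C@@]2(O)[C@@H](O)[C@@H]([C@H]1O[Si](CC)(CC)CC)[C@H](OC)C=C2
F0 | step 11 | none | none
F4 | step 12 | 2-methoxy-6-(4-methoxybenzyloxy)-5-oxocyclohex-3-ene-1-carbaldehyde | O=C1C=C[C@@H](OC)[C@H](C=O)[C@@H]1OCc2ccc(OC)cc2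
F5 | step 12 | 5-(hydroxymethyl)-4-methoxy-6-(4-methoxybenzyloxy)cyclohex-2-en-1-one | O=C1C=C[C@@H](OC)[C@H](CO)[C@@H]1OCc2ccc(OC)cc2
F6 | step 12 | tert-butyldimethylsilyl ether of F5 | O=C1C=C[C@@H](OC)[C@H](CO[Si](C)(C)C(C)(C)C)[C@@H]1OCc2ccc(OC)cc2
F7 | step 12 | 3-methylidene diene from F6 | C=C1C=C[C@@H](OC)[C@H](CO[Si](C)(C)C(C)(C)C)[C@@H]1OCc2ccc(OC)cc2
F8 | step 12 | bromohydrin from F7 | BrC[C@]1(O)C=C[C@@H](OC)[C@H](CO[Si](C)(C)C(C)(C)C)[C@@H]1OCc2ccc(OC)cc2
F9 | step 12 | spiro-oxirane with silyloxymethyl arm | C1O[C@]12C=C[C@@H](OC)[C@H](CO[Si](C)(C)C(C)(C)C)[C@@H]2OCc3ccc(OC)cc3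
F10 | step 12 | spiro-oxirane with hydroxymethyl arm | C1O[C@]12C=C[C@@H](OC)[C@H](CO)[C@@H]2OCc3ccc(OC)cc3
F11 | step 13 | C6 epimer (1S) of 22 | C1O[C@]12C=C[C@@H](OC)[C@H]([C@H](O)C[N+](=O)[O-])[C@@H]2OCc3ccc(OC)cc3
F12 | step 13 | α-nitro ketone from 22 and F11 | C1O[C@]12C=C[C@@H](OC)[C@H](C(=O)C[N+](=O)[O-])[C@@H]2OCc3ccc(OC)cc3
F13 | step 19 | N-[(E)-dodec-2-enoyl] derivative of 27 | CCCCCCCCC/C=C/C(=O)N[C@H]1C[C@@]2(O)[C@@H](O)[C@@H]([C@H]1O)[C@H](OC)C=C2
F14 | step 19 | O6-tert-butyldimethylsilyl ether of F13 | CCCCCCCCC/C=C/C(=O)N[C@H]1C[C@@]2(O)[C@@H](O)[C@@H]([C@H]1O[Si](C)(C)C(C)(C)C)[C@H](OC)C=C2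
F15 | step 19 | C8–C9 exo-epoxide of F14 | CCCCCCCCC/C=C/C(=O)N[C@H]1C[C@@]2(O)[C@@H](O)[C@@H]([C@H]1O[Si](C)(C)C(C)(C)C)[C@H](OC)[C@@H]1O[C@@H]12
F16 | step 19 | C4 ketone of F15 | CCCCCCCCC/C=C/C(=O)N[C@H]1C[C@@]2(O)C(=O)[C@@H]([C@H]1O[Si](C)(C)C(C)(C)C)[C@H](OC)[C@@H]1O[C@@H]12
A1 | alternative 1 | cis-fused oxazolidinone across C1 and C6 of the epoxy ketol | O=C4N[C@H]1C[C@@]2(O)C(=O)[C@@H]([C@H]1O4)[C@H](OC)[C@@H]1O[C@@H]12
A2 | alternative 1 | C6 carbamate of the nitrogen-free epoxy ketol | NC(=O)O[C@H]1CC[C@@]2(O)C(=O)[C@@H]1[C@H](OC)[C@@H]3O[C@@H]32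
A3 | alternative 2 | isoxazoline-bridged bicyclo[3.3.1]nonene | CC(C)(C)OC(=O)N[C@H]1C[C@@]2(O[Si](C)(C)C)C3=NO[C@@H]1[C@H]3[C@H](OC)C=C2
A4 | alternative 2 | (Z,Z)-cyclooctadiene aldoxime | CC(C)(C)OC(=O)N[C@H]1C[C@@](O[Si](C)(C)C)(C=NO)/C=C\[C@@H](OC)/C=C\1
A5 | alternative 3 | C7 methyl ether with C8 vinyl bromide | O=C4N[C@H]1C[C@@]2(O[Si](CC)(CC)CC)C(=O)[C@@H]([C@H]1O4)[C@H](OC)C(Br)=C2
A6 | alternative 3 | exo gem-dibromocyclopropane fused at C7–C9 of the bicyclo[3.2.1]octanone | O=C4N[C@H]1C[C@@]2(O[Si](CC)(CC)CC)C(=O)[C@@H]([C@H]1O4)[C@H]3[C@@H]2C3(Br)Br
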